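Ring B (C5–C6–C7–C8–C9–C10) is closed last, by Lewis-acid addition of the C5=C10 double bond of an intact ring A to a tethered C9 α-keto ester (Prins/carbonyl-ene type). The step exploits the C9 tertiary α-hydroxy acid beside quaternary C10 and the C6 oxygen: in the open precursor C6 is an enantiopure silyloxy carbon, joined to C9 by the Z C7=C8 bond. One operation forms the C9–C10 bond, sets C9 and C10 under control of C6 and, by 1,2-hydride shift from C6 to C5, delivers the trans-fused C6 ketone. Hydride reduction from the α face and acylation then give the 6β-ester.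

Key step: step 7

Remark: ring carbons carry drimane numbers (ring A = C1–C5 and C10, ring B = C5–C10, C11 = carboxyl carbon on C9, C12 = carbon on C8); silyl ether 2 and di-tert-butyl oxalate are taken as commercial.

Step 1
Reactants: 1 β-cyclocitral (2,6,6-trimethylcyclohex-1-ene-1-carbaldehyde); 2 tert-butyl(diphenyl)(prop-2-yn-1-yloxy)silane
Product: 4 rac-4-[(tert-butyldiphenylsilyl)oxy]-1-(2,6,6-trimethylcyclohex-1-en-1-yl)but-2-yn-1-ol, via lithium acetylide 3 (not isolated)
Conditions: 2, n-BuLi, THF, −78 °C; then 1, −78 to 0 °C; H2O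
Reagents that add atoms: none
Why: 1,2-addition of a lithium acetylide to the hindered enal (C10 is fully substituted, so conjugate addition does not compete) joins C6 to C7, C8 and C12; the carbinol is racemic because C6 is reset in step 3.

Step 2
Reactants: 4 rac-4-[(tert-butyldiphenylsilyl)oxy]-1-(2,6,6-trimethylcyclohex-1-en-1-yl)but-2-yn-1-ol
Product: 5 4-[(tert-butyldiphenylsilyl)oxy]-1-(2,6,6-trimethylcyclohex-1-en-1-yl)but-2-yn-1-one
Conditions: activated MnO2, CH2Cl2, rt
Reagents that add atoms: none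
Why: MnO2 oxidation of an alcohol that is both allylic and propargylic gives the ynone without touching the silyl ether.

Step 3
Reactants: 5 4-[(tert-butyldiphenylsilyl)oxy]-1-(2,6,6-trimethylcyclohex-1-en-1-yl)but-2-yn-1-one
Product: 6 (1R)-4-[(tert-butyldiphenylsilyl)oxy]-1-(2,6,6-trimethylcyclohex-1-en-1-yl)but-2-yn-1-ol
Conditions: Ru[(S,S)-TsDPEN](p-cymene) (1–2 mol %), i-PrOH, rt
Reagents that add atoms: none
Why: Noyori asymmetric transfer hydrogenation of an alkynyl ketone, in which the catalyst tells the slim alkynyl group from the bulky cyclohexenyl group; by analogy with alkyl alkynyl ketones the (S,S)-catalyst should set C6 as (R), and the (R,R)-catalyst would be used if the opposite sense were found.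

Step 4
Reactants: 6 (1R)-4-[(tert-butyldiphenylsilyl)oxy]-1-(2,6,6-trimethylcyclohex-1-en-1-yl)but-2-yn-1-ol
Product: 8 (1R,2Z)-4-[(tert-butyldiphenylsilyl)oxy]-3-iodo-1-(2,6,6-trimethylcyclohex-1-en-1-yl)but-2-en-1-ol, via cyclic alkenylalanate 7 (not isolated)
Conditions: Red-Al, THF, 0 °C; EtOAc; then I2, THF, −78 to 0 °C; aq. Rochelle salt
Reagents that add atoms: iodine, II
Why: hydroxyl-directed trans-hydroalumination of a propargylic alcohol followed by iodinolysis places hydride on C7 and aluminium, then iodine, on C8 within a five-membered alkoxyalanate, so iodine ends cis to C6 (Z) and C6 is untouched.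

Step 5
Reactants: 8 (1R,2Z)-4-[(tert-butyldiphenylsilyl)oxy]-3-iodo-1-(2,6,6-trimethylcyclohex-1-en-1-yl)but-2-en-1-ol
Product: 9 (1R,2Z)-1-[(tert-butyldimethylsilyl)oxy]-4-[(tert-butyldiphenylsilyl)oxy]-3-iodo-1-(2,6,6-trimethylcyclohex-1-en-1-yl)but-2-ene
Conditions: TBSOTf, 2,6-lutidine, CH2Cl2, −78 to 0 °C
Reagents that add atoms: tert-butyldimethylsilyl triflate, CC(C)(C)[Si](C)(C)OS(=O)(=O)C(F)(F)F
Why: silylation of the hindered secondary alcohol with a silyl triflate prevents hemiketal and furan formation once the C9 ketone is in place and supplies the bulky group that later directs the ring closure.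

Step 6
Reactants: 9 (1R,2Z)-1-[(tert-butyldimethylsilyl)oxy]-4-[(tert-butyldiphenylsilyl)oxy]-3-iodo-1-(2,6,6-trimethylcyclohex-1-en-1-yl)but-2-ene
Product: 11 tert-butyl (3Z,5R)-5-[(tert-butyldimethylsilyl)oxy]-3-{[(tert-butyldiphenylsilyl)oxy]methyl}-2-oxo-5-(2,6,6-trimethylcyclohex-1-en-1-yl)pent-3-enoate, via alkenyllithium 10 (not isolated)
Conditions: t-BuLi (2.1 equiv), Et2O, −78 °C; cannulated into di-tert-butyl oxalate (3 equiv), THF, −78 °C; H2O
Reagents that add atoms: di-tert-butyl oxalate, CC(C)(C)OC(=O)C(=O)OC(C)(C)C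
Why: iodine–lithium exchange with retention of alkene geometry and acylation of the alkenyllithium by an oxalate diester (the tetrahedral adduct survives at −78 °C and prevents double addition) install C9 and C11 cis to C6.

Step 7
Reactants: 11 tert-butyl (3Z,5R)-5-[(tert-butyldimethylsilyl)oxy]-3-{[(tert-butyldiphenylsilyl)oxy]methyl}-2-oxo-5-(2,6,6-trimethylcyclohex-1-en-1-yl)pent-3-enoate
Product: 14 tert-butyl (5S,9S,10S)-12-[(tert-butyldiphenylsilyl)oxy]-9-hydroxy-6-oxodrim-7-en-11-oate, via C5 carbocation 12 (not isolated), via O-silyl oxocarbenium ion 13 (not isolated)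
Conditions: SnCl4 (1.2 equiv, promoter), CH2Cl2, −78 to −40 °C; then 1 M HCl, THF, 0 °C
Reagents that add atoms: none
Why: Proposed new method: SnCl4 binds the α-keto ester of 11 and the nucleophilic tetrasubstituted C5=C10 bond adds through C10 to the C9 carbonyl carbon to give the tertiary C5 cation 12, whose only β-hydrogen is on C6, so a 1,2-hydride shift to C5 gives the O-silyl oxocarbenium ion 13, which loses silicon to leave the C6 ketone; the closest known reaction type is the Lewis-acid intramolecular carbonyl-ene (Prins) cyclisation of olefinic α-keto esters, here in the unprecedented mode in which the hydrogen comes from the tether carbinol carbon, with a Prins-pinacol-like termination. Ring B closes 6-endo-trig with respect to the C5=C10 bond and 6-exo-trig with respect to the C9 carbonyl. C10 is controlled by the C6 stereocentre, because allylic strain with the C4 gem-dimethyl and C10 methyl groups holds the C6 hydrogen near the ring-A plane, the Z-alkene tether on one face and the silyloxy group on the other, so that C9 is delivered anti to the C6–O bond. C9 is controlled by the approach geometry, in which the bulky ester turns away from ring A and the carbonyl oxygen lies over it, and this should give the 9α-hydroxyl trans to the C10 methyl group. C5 is set by the suprafacial hydride shift on the α face and is in any case epimerisable next to the ketone toward the trans ring fusion. The step needs attack at C10 and not at C5 (which would give a spiro five-membered ring) and activation of the keto ester and not of the allylic silyl ether, which are secured by shielding of C5 by the gem-dimethyl group, by the span of the Z tether from C6 to C10 and by preferential binding of tin to the 1,2-dicarbonyl unit at low temperature.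

Step 8
Reactants: 14 tert-butyl (5S,9S,10S)-12-[(tert-butyldiphenylsilyl)oxy]-9-hydroxy-6-oxodrim-7-en-11-oate
Product: 15 tert-butyl (5S,6R,9S,10S)-12-[(tert-butyldiphenylsilyl)oxy]-6,9-dihydroxydrim-7-en-11-oate
Conditions: NaBH4, CeCl3·7H2O, MeOH, −40 to 0 °C
Reagents that add atoms: none
Why: Luche 1,2-reduction of the enone, in which hydride should attack C6 from the α face because the β face is blocked by the syn-axial C10 and C4β methyl groups, giving the axial 6β-alcohol.

Step 9
Reactants: 16 (2E,4E)-hexa-2,4-dienal (sorbaldehyde)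
Product: 17 (2E,4E,6E)-octa-2,4,6-trienoic acid
Conditions: malonic acid, pyridine, piperidine (cat.), 90 °C
Reagents that add atoms: malonic acid, OC(=O)CC(=O)O
Why: Knoevenagel–Doebner condensation with decarboxylation gives the E-configured new double bond and extends the dienal to the trienoic acid.

Step 10
Reactants: 15 tert-butyl (5S,6R,9S,10S)-12-[(tert-butyldiphenylsilyl)oxy]-6,9-dihydroxydrim-7-en-11-oate; 17 (2E,4E,6E)-octa-2,4,6-trienoic acid
Product: 19 tert-butyl (5S,6R,9S,10S)-12-[(tert-butyldiphenylsilyl)oxy]-9-hydroxy-6-[(2E,4E,6E)-octa-2,4,6-trienoyloxy]drim-7-en-11-oate, via mixed anhydride 18 (not isolated)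
Conditions: 17, 2,4,6-trichlorobenzoyl chloride, Et3N, toluene, rt; then 15, DMAP, toluene, rt to 40 °C
Reagents that add atoms: none
Why: Yamaguchi esterification acylates the secondary 6β-hydroxyl, while the tertiary C9 hydroxyl next to quaternary C10 stays free.

Step 11
Reactants: 19 tert-butyl (5S,6R,9S,10S)-12-[(tert-butyldiphenylsilyl)oxy]-9-hydroxy-6-[(2E,4E,6E)-octa-2,4,6-trienoyloxy]drim-7-en-11-oate
Product: 20 tert-butyl (5S,6R,9S,10S)-9,12-dihydroxy-6-[(2E,4E,6E)-octa-2,4,6-trienoyloxy]drim-7-en-11-oate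
Conditions: HF·pyridine, pyridine, THF, 0 °C to rt
Reagents that add atoms: none
Why: buffered fluoride cleavage of the primary silyl ether leaves both esters intact, and the bulky tert-butyl ester resists lactonisation onto the freed C12 hydroxyl.

Step 12
Reactants: 20 tert-butyl (5S,6R,9S,10S)-9,12-dihydroxy-6-[(2E,4E,6E)-octa-2,4,6-trienoyloxy]drim-7-en-11-oate
Product: 21 tert-butyl (5S,6R,9S,10S)-9-hydroxy-6-[(2E,4E,6E)-octa-2,4,6-trienoyloxy]-12-oxodrim-7-en-11-oate
Conditions: activated MnO2, CH2Cl2, rt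
Reagents that add atoms: none
Why: MnO2 oxidises the primary allylic alcohol to the C7=C8 enal, and the product has no enolisable hydrogen at C9 that could expel the C6 acyloxy group.

Step 13
Reactants: 21 tert-butyl (5S,6R,9S,10S)-9-hydroxy-6-[(2E,4E,6E)-octa-2,4,6-trienoyloxy]-12-oxodrim-7-en-11-oate
Product: 22 ustusoic acid B, (5S,6R,9S,10S)-9-hydroxy-6-[(2E,4E,6E)-octa-2,4,6-trienoyloxy]-12-oxodrim-7-en-11-oic acid
Conditions: TFA, CH2Cl2, 0 °C
Reagents that add atoms: none
Why: acidolysis of the tert-butyl ester (loss of isobutene) frees the C11 acid without hydrolysing the C6 ester; ionisation at C6 or C9 is disfavoured by the adjacent enal and carboxyl groups.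

Compound list
1 | β-cyclocitral, 2,6,6-trimethylcyclohex-1-ene-1-carbaldehyde | CC1=C(C=O)C(C)(C)CCC1 | starting material
2 | tert-butyl(diphenyl)(prop-2-yn-1-yloxy)silane | C#CCO[Si](c1ccccc1)(c1ccccc1)C(C)(C)C | starting material
3 | lithium acetylide of 2 | [Li]C#CCO[Si](c1ccccc1)(c1ccccc1)C(C)(C)C | intermediate (not isolated)
4 | rac-4-[(tert-butyldiphenylsilyl)oxy]-1-(2,6,6-trimethylcyclohex-1-en-1-yl)but-2-yn-1-ol | OC(C#CCO[Si](c1ccccc1)(c1ccccc1)C(C)(C)C)C1=C(C)CCCC1(C)C | intermediate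
5 | 4-[(tert-butyldiphenylsilyl)oxy]-1-(2,6,6-trimethylcyclohex-1-en-1-yl)but-2-yn-1-one | O=C(C#CCO[Si](c1ccccc1)(c1ccccc1)C(C)(C)C)C1=C(C)CCCC1(C)C | intermediate
6 | (1R)-4-[(tert-butyldiphenylsilyl)oxy]-1-(2,6,6-trimethylcyclohex-1-en-1-yl)but-2-yn-1-ol | O[C@H](C#CCO[Si](c1ccccc1)(c1ccccc1)C(C)(C)C)C1=C(C)CCCC1(C)C | intermediate
7 | sodium cyclic alkenyl(alkoxy)bis(2-methoxyethoxy)aluminate from 6 (Al on C8, O on C6) | [Na+].COCCO[Al-]1(OCCOC)O[C@@H](C2=C(C)CCCC2(C)C)C=C1CO[Si](c1ccccc1)(c1ccccc1)C(C)(C)C | intermediate (not isolated)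
8 | (1R,2Z)-4-[(tert-butyldiphenylsilyl)oxy]-3-iodo-1-(2,6,6-trimethylcyclohex-1-en-1-yl)but-2-en-1-ol | O[C@H](/C=C(\I)CO[Si](c1ccccc1)(c1ccccc1)C(C)(C)C)C1=C(C)CCCC1(C)C | intermediate
9 | (1R,2Z)-1-[(tert-butyldimethylsilyl)oxy]-4-[(tert-butyldiphenylsilyl)oxy]-3-iodo-1-(2,6,6-trimethylcyclohex-1-en-1-yl)but-2-ene | CC(C)(C)[Si](C)(C)O[C@H](/C=C(\I)CO[Si](c1ccccc1)(c1ccccc1)C(C)(C)C)C1=C(C)CCCC1(C)C | intermediate
10 | alkenyllithium from 9 (Li on C8, cis to C6) | CC(C)(C)[Si](C)(C)O[C@H](/C=C(\[Li])CO[Si](c1ccccc1)(c1ccccc1)C(C)(C)C)C1=C(C)CCCC1(C)C | intermediate (not isolated)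
11 | tert-butyl (3Z,5R)-5-[(tert-butyldimethylsilyl)oxy]-3-{[(tert-butyldiphenylsilyl)oxy]methyl}-2-oxo-5-(2,6,6-trimethylcyclohex-1-en-1-yl)pent-3-enoate | CC(C)(C)[Si](C)(C)O[C@H](/C=C(\C(=O)C(=O)OC(C)(C)C)CO[Si](c1ccccc1)(c1ccccc1)C(C)(C)C)C1=C(C)CCCC1(C)C | intermediate
12 | C5 carbocation after C9–C10 bond formation (6β-silyloxy, 9α-O, 10β-methyl; tin on O9 not drawn) | CC(C)(C)[Si](C)(C)O[C@@H]1C=C(CO[Si](c3ccccc3)(c3ccccc3)C(C)(C)C)[C@](O)(C(=O)OC(C)(C)C)[C@@]2(C)CCCC(C)(C)[C+]12 | intermediate (not isolated)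
13 | O-silyl oxocarbenium ion at C6 after 1,2-hydride shift (5α-H) | CC(C)(C)[Si](C)(C)[O+]=C1C=C(CO[Si](c3ccccc3)(c3ccccc3)C(C)(C)C)[C@](O)(C(=O)OC(C)(C)C)[C@@]2(C)CCCC(C)(C)[C@H]12 | intermediate (not isolated)
14 | tert-butyl (5S,9S,10S)-12-[(tert-butyldiphenylsilyl)oxy]-9-hydroxy-6-oxodrim-7-en-11-oate (5α-H, 9α-OH, 10β-methyl) | O=C1C=C(CO[Si](c3ccccc3)(c3ccccc3)C(C)(C)C)[C@](O)(C(=O)OC(C)(C)C)[C@@]2(C)CCCC(C)(C)[C@H]12 | intermediate
15 | tert-butyl (5S,6R,9S,10S)-12-[(tert-butyldiphenylsilyl)oxy]-6,9-dihydroxydrim-7-en-11-oate (6β-OH) | O[C@@H]1C=C(CO[Si](c3ccccc3)(c3ccccc3)C(C)(C)C)[C@](O)(C(=O)OC(C)(C)C)[C@@]2(C)CCCC(C)(C)[C@H]12 | intermediate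
16 | (2E,4E)-hexa-2,4-dienal (sorbaldehyde) | C/C=C/C=C/C=O | starting material
17 | (2E,4E,6E)-octa-2,4,6-trienoic acid | C/C=C/C=C/C=C/C(=O)O | intermediate
18 | (2E,4E,6E)-octa-2,4,6-trienoic 2,4,6-trichlorobenzoic anhydride | C/C=C/C=C/C=C/C(=O)OC(=O)c1c(Cl)cc(Cl)cc1Cl | intermediate (not isolated)
19 | tert-butyl (5S,6R,9S,10S)-12-[(tert-butyldiphenylsilyl)oxy]-9-hydroxy-6-[(2E,4E,6E)-octa-2,4,6-trienoyloxy]drim-7-en-11-oate | C/C=C/C=C/C=C/C(=O)O[C@@H]1C=C(CO[Si](c3ccccc3)(c3ccccc3)C(C)(C)C)[C@](O)(C(=O)OC(C)(C)C)[C@@]2(C)CCCC(C)(C)[C@H]12 | intermediate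
20 | tert-butyl (5S,6R,9S,10S)-9,12-dihydroxy-6-[(2E,4E,6E)-octa-2,4,6-trienoyloxy]drim-7-en-11-oate | C/C=C/C=C/C=C/C(=O)O[C@@H]1C=C(CO)[C@](O)(C(=O)OC(C)(C)C)[C@@]2(C)CCCC(C)(C)[C@H]12 | intermediate
21 | tert-butyl (5S,6R,9S,10S)-9-hydroxy-6-[(2E,4E,6E)-octa-2,4,6-trienoyloxy]-12-oxodrim-7-en-11-oate | C/C=C/C=C/C=C/C(=O)O[C@@H]1C=C(C=O)[C@](O)(C(=O)OC(C)(C)C)[C@@]2(C)CCCC(C)(C)[C@H]12 | intermediate
22 | ustusoic acid B | C/C=C/C=C/C=C/C(=O)O[C@@H]1C=C(C=O)[C@](O)(C(=O)O)[C@@]2(C)CCCC(C)(C)[C@H]12 | target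

Total steps: 13. Longest linear sequence: 12 (steps 1–8 and 10–13).

Steps most likely to fail

1. Step 7 (Proposed new method). What may go wrong: ionisation of the doubly allylic C6 silyl ether before the C–C bond forms, closure at C5 to a spiro five-membered ring, or methyl migration in the C5 cation in place of the hydride shift. The fallback uses known chemistry, sets out from 1 and 2 and comes back at 14; its cost is a resolution. Methylmagnesium bromide adds to 1 to give the carbinol 1-(2,6,6-trimethylcyclohex-1-en-1-yl)ethanol F1, MnO2 gives the methyl ketone F2, and TBSOTf/Et3N gives the 2-silyloxy diene F3. Alkyne 2 is carboxylated (n-BuLi, then Boc2O) to tert-butyl 4-[(tert-butyldiphenylsilyl)oxy]but-2-ynoate F4. A thermal Diels–Alder reaction of F3 with F4 (toluene, 120 °C, sealed tube) closes ring B, with the nucleophilic diene terminus C7 bonding to C8 and C10 to C9, to give the cyclohexa-1,4-dienyl silyl ether F5. Aqueous HCl and then DBU give the conjugated trans-fused keto ester F6 with hydrogen at C9. Its extended enolate (KHMDS, THF, −78 °C) is hydroxylated at C9 with 2-(phenylsulfonyl)-3-phenyloxaziridine, anti to the C10 methyl group, to give 14 together with its enantiomer F7, and preparative HPLC on a chiral stationary phase returns 14.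

2. Step 6. What may go wrong: O-to-C silyl migration or β-elimination of silanolate in the alkenyllithium, and double addition to the oxalate. The fallback sets out from 9 and comes back at 11. Nozaki–Hiyama–Kishi coupling of iodide 9 with tert-butyl glyoxylate (CrCl2, NiCl2 cat., DMF, rt) gives the α-hydroxy ester F8 as a mixture of C9 epimers, and Dess–Martin oxidation converts both epimers into 11.

3. Step 10. What may go wrong: slow acylation of the axial C6 hydroxyl flanked by two syn-axial methyl groups, with isomerisation of the trienoyl unit under forcing conditions. The fallback sets out from 15 and comes back at 19. Acylation with the small, reactive diethylphosphonoacetic acid (DCC, DMAP, CH2Cl2) gives the phosphonoacetate F9, and Horner–Wadsworth–Emmons olefination with sorbaldehyde 16 (LiCl, DBU, MeCN) builds the E-configured trienoate on the ester to give 19.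

Further compounds
F1 | step 7 | 1-(2,6,6-trimethylcyclohex-1-en-1-yl)ethanol (racemic) | CC(O)C1=C(C)CCCC1(C)C
F2 | step 7 | 1-(2,6,6-trimethylcyclohex-1-en-1-yl)ethanone | CC(=O)C1=C(C)CCCC1(C)C
F3 | step 7 | tert-butyldimethyl{[1-(2,6,6-trimethylcyclohex-1-en-1-yl)ethenyl]oxy}silane | C=C(O[Si](C)(C)C(C)(C)C)C1=C(C)CCCC1(C)C
F4 | step 7 | tert-butyl 4-[(tert-butyldiphenylsilyl)oxy]but-2-ynoate | CC(C)(C)OC(=O)C#CCO[Si](c1ccccc1)(c1ccccc1)C(C)(C)C
F5 | step 7 | tert-butyl 6-[(tert-butyldimethylsilyl)oxy]-12-[(tert-butyldiphenylsilyl)oxy]drima-5,8-dien-11-oate (racemic) | CC(C)(C)[Si](C)(C)OC1=C2C(C)(C)CCCC2(C)C(C(=O)OC(C)(C)C)=C(CO[Si](c3ccccc3)(c3ccccc3)C(C)(C)C)C1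
F6 | step 7 | tert-butyl 12-[(tert-butyldiphenylsilyl)oxy]-6-oxodrim-7-en-11-oate (racemic; 5α-H, 9α-H, 10β-methyl relative configuration shown) | O=C1C=C(CO[Si](c3ccccc3)(c3ccccc3)C(C)(C)C)[C@H](C(=O)OC(C)(C)C)[C@@]2(C)CCCC(C)(C)[C@H]12
F7 | step 7 | enantiomer of 14, formed with 14 as the racemate | O=C1C=C(CO[Si](c3ccccc3)(c3ccccc3)C(C)(C)C)[C@@](O)(C(=O)OC(C)(C)C)[C@]2(C)CCCC(C)(C)[C@@H]12
F8 | step 6 | tert-butyl (3Z,5R)-5-[(tert-butyldimethylsilyl)oxy]-3-{[(tert-butyldiphenylsilyl)oxy]methyl}-2-hydroxy-5-(2,6,6-trimethylcyclohex-1-en-1-yl)pent-3-enoate (both C2 epimers) | CC(C)(C)[Si](C)(C)O[C@H](/C=C(\C(O)C(=O)OC(C)(C)C)CO[Si](c1ccccc1)(c1ccccc1)C(C)(C)C)C1=C(C)CCCC1(C)C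
F9 | step 10 | tert-butyl (5S,6R,9S,10S)-12-[(tert-butyldiphenylsilyl)oxy]-6-[(diethoxyphosphoryl)acetoxy]-9-hydroxydrim-7-en-11-oate | CCOP(=O)(OCC)CC(=O)O[C@@H]1C=C(CO[Si](c3ccccc3)(c3ccccc3)C(C)(C)C)[C@](O)(C(=O)OC(C)(C)C)[C@@]2(C)CCCC(C)(C)[C@H]12
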